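**Strategy.** The C-ring is read as an aldol retron: C3, which carries oxygen, is bonded to C2, which carries O1 and phenyl. C2 and the C3 oxygen are therefore first joined as a benzylidene acetal, so that O1, C2, the C3 oxygen, C3, C4, C4a and C8a form a seven-membered 1,3-dioxepin-5-one made from a 2-hydroxyacetophenone and benzaldehyde dimethyl acetal. A chiral Brønsted acid then ionises this racemic acetal and lets the enediol carbon C3 attack the O1-aryl oxocarbenium carbon C2: C2 moves from oxygen to carbon, the ring contracts to the pyranone, and the C2–C3 bond and both stereocentres arise in one catalytic operation. Acylation and debenzylation finish the synthesis.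

Key step: step 3

Remark: atom labels follow the chromanone numbering of the target; the sense of induction of the chiral acid in step 3 cannot be predicted from precedent, so the catalyst antipode that leads to (2R,3R) is assumed.

**Step 1**
Reactants: 1 1-[2,4-bis(benzyloxy)-6-hydroxyphenyl]ethan-1-one
Product: 4 1-[2,4-bis(benzyloxy)-6-hydroxyphenyl]-2-hydroxyethan-1-one, via bis(trimethylsilyl) enol ether 2 (not isolated), via bis(trimethylsilyl) hydroxy ketone 3 (not isolated)
Conditions: LiHMDS (2.2 equiv), THF, −78 °C, then TMSCl; mCPBA, NaHCO3, CH2Cl2, 0 °C; aq. HCl, THF, 0 °C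
Reagents that add atoms: mCPBA, OOC(=O)c1cccc(Cl)c1 (the new α-oxygen); chlorotrimethylsilane, C[Si](C)(C)Cl (silyl groups of 2 and 3 only, lost again in the acidic work-up)
Why: Rubottom oxidation: phenoxide and kinetic methyl-ketone enolate are trapped as 2, the peracid epoxidises the electron-rich enol ether, 1,4-silyl shift gives 3 and dilute acid frees both hydroxyls; no stereocentre is formed.

**Step 2**
Reactants: 4 1-[2,4-bis(benzyloxy)-6-hydroxyphenyl]-2-hydroxyethan-1-one; 5 benzaldehyde dimethyl acetal
Product: 7 rac-6,8-bis(benzyloxy)-2-phenyl-4H-1,3-benzodioxepin-5-one, via mixed methyl acetal 6 (not isolated)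
Conditions: PPTS (10 mol %), 5 Å MS, toluene, 60 °C
Reagents that add atoms: benzaldehyde dimethyl acetal (5), COC(OC)c1ccccc1
Why: Acid-catalysed transacetalisation: the primary alcohol exchanges first to 6, whose oxocarbenium ion is captured by the ortho phenol to close the seven-membered aryl alkyl acetal while the sieves take up methanol; the acetal centre forms racemic, which does not matter because step 3 erases it.

**Step 3**
Reactants: 7 rac-6,8-bis(benzyloxy)-2-phenyl-4H-1,3-benzodioxepin-5-one
Product: 9 (2R,3R)-5,7-bis(benzyloxy)-3-hydroxy-2-phenyl-2,3-dihydro-4H-chromen-4-one, via oxocarbenium enediol ion 8 (not isolated)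
Conditions: 3,3'-bis(2,4,6-triisopropylphenyl)-BINOL N-triflyl phosphoramide (10 mol %) as the single enantiomer that gives (2R,3R)-9, 5 Å MS, toluene (0.02 M), 50 °C
Reagents that add atoms: none
Why: Proposed new method: the acid protonates the aryl alkyl acetal of 7 and cleaves the bond between C2 and the acetal oxygen, which erases the only (racemic) stereocentre and gives, after acid-mediated enolisation of the freed 2-hydroxy ketone, the O1-aryl oxocarbenium/(Z)-enediol ion 8 paired with the chiral anion; C3 of the enediol then adds to C2 (6-endo-trig at C2=O1+, enolendo at the nucleophile), so that C2 has moved from oxygen to carbon, the former acetal oxygen is left outside the ring as the 3-hydroxyl, and the seven-membered ring has contracted to the pyranone. The closest known reaction types are the Petasis–Ferrier rearrangement and its chiral-phosphoric-acid-catalysed aza variant (O-to-C shift through an oxocarbenium or iminium/enol pair), the Lewis-acid ring contraction of 4,5-dihydro-1,3-dioxepins to tetrahydrofuran-3-carbaldehydes, and chiral-Brønsted-acid-catalysed Prins and oxa-Pictet–Spengler cyclisations of oxocarbenium ions; new here are the 1,2-relationship (the enol carbon itself carries the departing oxygen) and the contraction by one ring atom. Both stereocentres are formed with the C2–C3 bond: the 2,3-trans relation should follow from a chair-like transition state with phenyl ((E)-oxocarbenium) and hydroxyl ((Z)-enediol) pseudo-equatorial and is also the thermodynamically preferred one, while the absolute configuration is under catalyst control, the anion holding the two enediol hydroxyls by hydrogen bonds and shielding one face of the oxocarbenium ion. The step needs C- over O-attack, closure over hydrolysis or intermolecular Friedel–Crafts benzylation, and one enolisation direction: O-attack or cleavage of the other acetal C–O bond only regenerates 7, so C–C bond formation is the sole irreversible exit, the tether makes the closure six-membered, the acyl group deactivates the arene, the ketone can enolise only towards C3, and the sieves exclude water.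

**Step 4**
Reactants: 9 (2R,3R)-5,7-bis(benzyloxy)-3-hydroxy-2-phenyl-2,3-dihydro-4H-chromen-4-one; 10 hexanoic anhydride
Product: 11 (2R,3R)-5,7-bis(benzyloxy)-4-oxo-2-phenyl-3,4-dihydro-2H-chromen-3-yl hexanoate
Conditions: pyridine, DMAP (cat.), CH2Cl2, 0 °C to rt
Reagents that add atoms: hexanoic anhydride (10), CCCCCC(=O)OC(=O)CCCCC
Why: DMAP-catalysed O-acylation of the only free hydroxyl; pyridine is too weak a base to enolise C3 or open the ring, so both stereocentres should be kept.

**Step 5**
Reactants: 11 (2R,3R)-5,7-bis(benzyloxy)-4-oxo-2-phenyl-3,4-dihydro-2H-chromen-3-yl hexanoate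
Product: 12 (2R,3R)-5,7-dihydroxy-4-oxo-2-phenyl-3,4-dihydro-2H-chromen-3-yl hexanoate
Conditions: H2 (1 atm), 10% Pd/C, EtOAc, rt
Reagents that add atoms: none
Why: Catalytic hydrogenolysis of the two aryl benzyl ethers; in ethyl acetate the aryl ketone, the ring C2–O1 bond and the ester should survive a short exposure, and no stereocentre is touched.

**Compound list**
1 | 1-[2,4-bis(benzyloxy)-6-hydroxyphenyl]ethan-1-one | CC(=O)c1c(O)cc(OCc2ccccc2)cc1OCc1ccccc1 | starting material
2 | {1-[2,4-bis(benzyloxy)-6-(trimethylsilyloxy)phenyl]ethenyloxy}trimethylsilane | C=C(O[Si](C)(C)C)c1c(O[Si](C)(C)C)cc(OCc2ccccc2)cc1OCc1ccccc1 | intermediate (not isolated)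
3 | 1-[2,4-bis(benzyloxy)-6-(trimethylsilyloxy)phenyl]-2-(trimethylsilyloxy)ethan-1-one | C[Si](C)(C)OCC(=O)c1c(O[Si](C)(C)C)cc(OCc2ccccc2)cc1OCc1ccccc1 | intermediate (not isolated)
4 | 1-[2,4-bis(benzyloxy)-6-hydroxyphenyl]-2-hydroxyethan-1-one | OCC(=O)c1c(O)cc(OCc2ccccc2)cc1OCc1ccccc1 | intermediate
5 | benzaldehyde dimethyl acetal | COC(OC)c1ccccc1 | starting material
6 | 1-[2,4-bis(benzyloxy)-6-hydroxyphenyl]-2-[methoxy(phenyl)methoxy]ethan-1-one (racemic) | COC(OCC(=O)c1c(O)cc(OCc2ccccc2)cc1OCc1ccccc1)c1ccccc1 | intermediate (not isolated)
7 | rac-6,8-bis(benzyloxy)-2-phenyl-4H-1,3-benzodioxepin-5-one | O=C1COC(c2ccccc2)Oc2cc(OCc3ccccc3)cc(OCc3ccccc3)c12 | intermediate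
8 | O1-aryl oxocarbenium (Z)-enediol cation from ring-opened 7 (counter-ion: anion of the chiral acid) | O/C=C(\O)c1c(OCc2ccccc2)cc(OCc2ccccc2)cc1[O+]=Cc1ccccc1 | intermediate (not isolated)
9 | (2R,3R)-5,7-bis(benzyloxy)-3-hydroxy-2-phenyl-2,3-dihydro-4H-chromen-4-one | O[C@H]1C(=O)c2c(OCc3ccccc3)cc(OCc3ccccc3)cc2O[C@@H]1c1ccccc1 | intermediate
10 | hexanoic anhydride | CCCCCC(=O)OC(=O)CCCCC | starting material
11 | (2R,3R)-5,7-bis(benzyloxy)-4-oxo-2-phenyl-3,4-dihydro-2H-chromen-3-yl hexanoate | CCCCCC(=O)O[C@H]1C(=O)c2c(OCc3ccccc3)cc(OCc3ccccc3)cc2O[C@@H]1c1ccccc1 | intermediate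
12 | (2R,3R)-5,7-dihydroxy-4-oxo-2-phenyl-3,4-dihydro-2H-chromen-3-yl hexanoate | CCCCCC(=O)O[C@H]1C(=O)c2c(O)cc(O)cc2O[C@@H]1c1ccccc1 | target

**Total step count:** 5. **Longest linear sequence:** 5 steps (1 to 12).

**Steps most likely to fail**

Step 3 (Proposed new method). The acetal may ionise without productive closure if enolisation is slow, so that hydrolysis, 1,3-dioxole formation or oligomerisation of the oxocarbenium ion takes over. The counter-anion may also discriminate the two faces poorly, and acid-mediated reopening of the product may erode its enantiopurity. The fallback uses known chemistry, sets out from 1 and returns at 9 by the classical chalcone epoxide construction, which does not pass through the dioxepinone. Claisen–Schmidt condensation of 1 with benzaldehyde (KOH, EtOH) would give (E)-1-[2,4-bis(benzyloxy)-6-hydroxyphenyl]-3-phenylprop-2-en-1-one F1. Etherification (NaH, MOMCl, DMF) would give (E)-1-[2,4-bis(benzyloxy)-6-(methoxymethoxy)phenyl]-3-phenylprop-2-en-1-one F2. Juliá–Colonna epoxidation (poly-L-leucine, urea–H2O2, DBU, THF) should give [2,4-bis(benzyloxy)-6-(methoxymethoxy)phenyl][(2R,3S)-3-phenyloxiran-2-yl]methanone F3. HCl in MeOH at 45 °C would then remove the MOM group, and the freed phenol should open the epoxide at the benzylic carbon (6-endo, inversion there, retention at the carbinol carbon) to give 9.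

Step 2. The seven-membered ring may fail to close, giving open-chain or oligomeric mixed acetals, or the acid needed for acetal exchange may already trigger an uncatalysed, racemic ring contraction. The fallback sets out from 4 and returns at 7 without acid: double O-alkylation with (dibromomethyl)benzene (Cs2CO3, MeCN, rt), in which the phenoxide is alkylated first and the resulting α-bromobenzyl aryl ether is captured by the primary hydroxyl. It makes no new compound (F0).

Step 1. The peracid may oxidise the electron-rich arene, or the double silylation may be incomplete and the labile aryl silyl ether lost before the oxidation. The fallback sets out from 1 and returns at 4 by direct oxygenation of the dipotassium dianion (KHMDS, THF, −78 °C) with 2-(phenylsulfonyl)-3-phenyloxaziridine, an enolate oxidation in place of the epoxidation of an enol silane. It makes no new compound (F0).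

**Further compounds**
F1 | step 3 | (E)-1-[2,4-bis(benzyloxy)-6-hydroxyphenyl]-3-phenylprop-2-en-1-one | O=C(/C=C/c1ccccc1)c1c(O)cc(OCc2ccccc2)cc1OCc1ccccc1
F2 | step 3 | (E)-1-[2,4-bis(benzyloxy)-6-(methoxymethoxy)phenyl]-3-phenylprop-2-en-1-one | O=C(/C=C/c1ccccc1)c1c(OCOC)cc(OCc2ccccc2)cc1OCc1ccccc1
F3 | step 3 | [2,4-bis(benzyloxy)-6-(methoxymethoxy)phenyl][(2R,3S)-3-phenyloxiran-2-yl]methanone | O=C([C@@H]1O[C@H]1c1ccccc1)c1c(OCOC)cc(OCc2ccccc2)cc1OCc1ccccc1
F0 | step 2 | none | none
F0 | step 1 | none | none
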